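**Assumptions.** The target is (−)-epiafzelechin 3-O-gallate, (2R,3R), 2,3-cis (both CIP descriptors checked against the SMILES). The facial sense of the step 6 catalyst is assigned by analogy with this catalyst family's dynamic kinetic resolution of 2-substituted cyclohexanones; confirm it by chiral HPLC on compound 10 and use the (R)/(R) catalyst if it is reversed.

## Retrosynthetic overview

1. Target 16 ⇐ global O-debenzylation of hexabenzyl ester 15 ⇐ acylation of tri-O-benzyl-epiafzelechin 10 with tri-O-benzylgalloyl chloride 14.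
2. 10 ⇐ asymmetric hydrogenation with dynamic kinetic resolution of racemic flavan-3-one 9, which sets C2 and C3 together as cis-(2R,3R).
3. 9 ⇐ Nef reaction of 3-nitroflavan 8 ⇐ conjugate reduction of 3-nitro-2H-chromene 7.
4. 7 ⇐ oxa-Michael addition of salicylaldehyde 3 to nitrostyrene 6, then intramolecular nitro-aldol (Henry) condensation that closes the pyran ring. This is the only ring formed; the three benzene rings are bought in.
5. Three branches: 3 from phloroglucinaldehyde, 6 from 4-benzyloxybenzaldehyde, 14 from gallic acid.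

## Route

**Step 1**
Reactants: 1, 2,4,6-trihydroxybenzaldehyde; 2, benzyl bromide
Product: 3, 2,4-bis(benzyloxy)-6-hydroxybenzaldehyde
Conditions: BnBr (2.05 equiv), K2CO3, DMF, 0 °C → rt; chromatography
Reagents that add atoms: benzyl bromide, BrCc1ccccc1
Why: Williamson etherification stops at the bis-ether because the remaining ortho-OH is deactivated by its hydrogen bond to the formyl group.

**Step 2**
Reactants: 4, 4-(benzyloxy)benzaldehyde; 5, nitromethane
Product: 6, (E)-1-(benzyloxy)-4-(2-nitrovinyl)benzene
Conditions: MeNO2, NH4OAc, AcOH, 100 °C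
Reagents that add atoms: nitromethane, C[N+](=O)[O-]
Why: Henry (nitro-aldol) condensation with dehydration gives the thermodynamically favoured, crystalline (E)-nitrostyrene.

**Step 3**
Reactants: 3, 2,4-bis(benzyloxy)-6-hydroxybenzaldehyde; 6, (E)-1-(benzyloxy)-4-(2-nitrovinyl)benzene (1.3–1.5 equiv)
Product: 7, (±)-5,7-bis(benzyloxy)-2-[4-(benzyloxy)phenyl]-3-nitro-2H-chromene
Conditions: DABCO (1 equiv), MeCN (concentrated), 60–80 °C
Reagents that add atoms: none
Why: Tandem oxa-Michael / intramolecular nitro-aldol (Henry) condensation: the phenoxide adds to the nitroalkene, the nitronate closes the pyran ring onto the ortho-formyl carbon (C3–C4 bond), and E1cB loss of water gives the nitrochromene; C2 is deliberately racemic because it is reset in step 6.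

**Step 4**
Reactants: 7, (±)-3-nitro-2H-chromene
Product: 8, (±)-5,7-bis(benzyloxy)-2-[4-(benzyloxy)phenyl]-3-nitrochromane (cis/trans mixture)
Conditions: NaBH4, THF/MeOH (10:1), 0 °C → rt; AcOH quench
Reagents that add atoms: none
Why: Conjugate (1,4) hydride reduction of the nitroalkene makes C4 a CH2 and leaves the benzyl ethers intact; the diastereomer ratio is irrelevant because C3 becomes sp2 in step 5.

**Step 5**
Reactants: 8, (±)-3-nitrochromane
Product: 9, (±)-5,7-bis(benzyloxy)-2-[4-(benzyloxy)phenyl]chroman-3-one (used crude, under argon)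
Conditions: NaOMe, MeOH/THF, 0 °C; then aq. TiCl3, NH4OAc buffer (pH ≈ 5), 0 °C → rt
Reagents that add atoms: water, O (carbonyl oxygen)
Why: McMurry-type reductive Nef reaction: Ti(III) reduces the nitronate to the imine, which hydrolyses to the ketone under buffered conditions that spare the benzyl ethers and the electron-rich A ring.

**Step 6**
Reactants: 9, (±)-flavan-3-one
Product: 10, (2R,3R)-5,7-bis(benzyloxy)-2-[4-(benzyloxy)phenyl]chroman-3-ol (2,3-cis; tri-O-benzyl-(−)-epiafzelechin)
Conditions: trans-RuH(η1-BH4)[(S)-xylbinap][(S)-daipen] (1 mol %), t-BuOK (5 mol %), i-PrOH/THF (3:1), H2 (10 atm), 25 °C, degassed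
Reagents that add atoms: none
Why: Noyori asymmetric hydrogenation with dynamic kinetic resolution: C2–H (α to the ketone, benzylic, α-oxy) epimerises quickly through the enolate, the catalyst delivers hydride anti to the C2 aryl group (giving 2,3-cis) and on the face that gives 3R, so only the (2R)-ketone is consumed and both stereocentres are set here.

**Step 7**
Reactants: 11, gallic acid; 2, benzyl bromide
Product: 12, benzyl 3,4,5-tris(benzyloxy)benzoate
Conditions: BnBr (4.5 equiv), K2CO3, DMF, 60 °C
Reagents that add atoms: benzyl bromide, BrCc1ccccc1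
Why: Exhaustive Williamson O-alkylation of the three phenols and the carboxylate.

**Step 8**
Reactants: 12, benzyl 3,4,5-tris(benzyloxy)benzoate
Product: 13, 3,4,5-tris(benzyloxy)benzoic acid
Conditions: NaOH, EtOH/THF/H2O, reflux; then aq. HCl
Reagents that add atoms: sodium hydroxide / water, [Na+].[OH-] / O
Why: Saponification cleaves only the benzyl ester; the aryl benzyl ethers are inert to hydroxide.

**Step 9**
Reactants: 13, 3,4,5-tris(benzyloxy)benzoic acid
Product: 14, 3,4,5-tris(benzyloxy)benzoyl chloride
Conditions: (COCl)2, cat. DMF, CH2Cl2, 0 °C → rt; concentrate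
Reagents that add atoms: oxalyl chloride, ClC(=O)C(=O)Cl (Cl)
Why: Acid chloride formation through Vilsmeier-type activation gives an acylating agent reactive enough for the hindered axial 3-OH.

**Step 10**
Reactants: 10, (2R,3R)-tri-O-benzyl-epiafzelechin; 14, 3,4,5-tris(benzyloxy)benzoyl chloride
Product: 15, (2R,3R)-5,7-bis(benzyloxy)-2-[4-(benzyloxy)phenyl]chroman-3-yl 3,4,5-tris(benzyloxy)benzoate
Conditions: DMAP, pyridine, CH2Cl2, 0 °C → rt
Reagents that add atoms: none
Why: DMAP-catalysed (nucleophilic catalysis) O-acylation breaks no bond at either stereocentre, so the cis-(2R,3R) configuration is retained.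

**Step 11**
Reactants: 15, hexabenzyl ester
Product: 16, (2R,3R)-5,7-dihydroxy-2-(4-hydroxyphenyl)chroman-3-yl 3,4,5-trihydroxybenzoate (target)
Conditions: H2 (1 atm), 20% Pd(OH)2/C, THF/MeOH, rt; filter under argon
Reagents that add atoms: none
Why: Catalytic hydrogenolysis removes all six O-benzyl ethers under neutral conditions that leave the gallate ester, the pyran C2–O bond and both stereocentres untouched.

## Compound list

1 | 2,4,6-trihydroxybenzaldehyde | O=Cc1c(O)cc(O)cc1O | starting material
2 | benzyl bromide | BrCc1ccccc1 | starting material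
3 | 2,4-bis(benzyloxy)-6-hydroxybenzaldehyde | O=Cc1c(O)cc(OCc2ccccc2)cc1OCc1ccccc1 | intermediate
4 | 4-(benzyloxy)benzaldehyde | O=Cc1ccc(OCc2ccccc2)cc1 | starting material
5 | nitromethane | C[N+](=O)[O-] | starting material
6 | (E)-1-(benzyloxy)-4-(2-nitrovinyl)benzene | O=[N+]([O-])/C=C/c1ccc(OCc2ccccc2)cc1 | intermediate
7 | (±)-5,7-bis(benzyloxy)-2-[4-(benzyloxy)phenyl]-3-nitro-2H-chromene | O=[N+]([O-])C1=Cc2c(OCc3ccccc3)cc(OCc3ccccc3)cc2OC1c1ccc(OCc2ccccc2)cc1 | intermediate (racemic)
8 | (±)-5,7-bis(benzyloxy)-2-[4-(benzyloxy)phenyl]-3-nitrochromane | O=[N+]([O-])C1Cc2c(OCc3ccccc3)cc(OCc3ccccc3)cc2OC1c1ccc(OCc2ccccc2)cc1 | intermediate (racemic, cis/trans mixture)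
9 | (±)-5,7-bis(benzyloxy)-2-[4-(benzyloxy)phenyl]chroman-3-one | O=C1Cc2c(OCc3ccccc3)cc(OCc3ccccc3)cc2OC1c1ccc(OCc2ccccc2)cc1 | intermediate (racemic)
10 | (2R,3R)-5,7-bis(benzyloxy)-2-[4-(benzyloxy)phenyl]chroman-3-ol | O[C@@H]1Cc2c(OCc3ccccc3)cc(OCc3ccccc3)cc2O[C@@H]1c1ccc(OCc2ccccc2)cc1 | intermediate
11 | gallic acid (3,4,5-trihydroxybenzoic acid) | OC(=O)c1cc(O)c(O)c(O)c1 | starting material
12 | benzyl 3,4,5-tris(benzyloxy)benzoate | O=C(OCc1ccccc1)c1cc(OCc2ccccc2)c(OCc2ccccc2)c(OCc2ccccc2)c1 | intermediate
13 | 3,4,5-tris(benzyloxy)benzoic acid | OC(=O)c1cc(OCc2ccccc2)c(OCc2ccccc2)c(OCc2ccccc2)c1 | intermediate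
14 | 3,4,5-tris(benzyloxy)benzoyl chloride | ClC(=O)c1cc(OCc2ccccc2)c(OCc2ccccc2)c(OCc2ccccc2)c1 | intermediate
15 | (2R,3R)-5,7-bis(benzyloxy)-2-[4-(benzyloxy)phenyl]chroman-3-yl 3,4,5-tris(benzyloxy)benzoate | O=C(O[C@@H]1Cc2c(OCc3ccccc3)cc(OCc3ccccc3)cc2O[C@@H]1c1ccc(OCc2ccccc2)cc1)c1cc(OCc2ccccc2)c(OCc2ccccc2)c(OCc2ccccc2)c1 | intermediate
16 | (2R,3R)-5,7-dihydroxy-2-(4-hydroxyphenyl)chroman-3-yl 3,4,5-trihydroxybenzoate | O=C(O[C@@H]1Cc2c(O)cc(O)cc2O[C@@H]1c1ccc(O)cc1)c1cc(O)c(O)c(O)c1 | target

## Summary

**Total steps:** 11.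
**Longest linear sequence:** 7 steps (1 or 2 → 3 → 4 → 5 → 6 → 10 → 11), i.e. 7/11 ≈ 0.64 of the total. The gallate branch is 7 → 8 → 9 and joins at step 10.

**Three steps most likely to fail, with fallbacks:**

1. **Step 3 (oxa-Michael / nitro-aldol annulation).** Both partners are electronically deactivated (electron-rich, hydrogen-bonded aldehyde; p-alkoxy nitrostyrene), so the reaction may stall at the reversible oxa-Michael adduct.
   Fallback: close the ring through the chalcone instead. Claisen–Schmidt condensation of 2-hydroxy-4,6-bis(benzyloxy)acetophenone with 4, then intramolecular oxa-Michael cyclisation (NaOAc, EtOH, reflux) to the flavanone. NaBH4 reduction, dehydration to the flav-3-ene, hydroboration–oxidation and Dess–Martin oxidation then rejoin the route at ketone 9.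

2. **Step 5 (Nef reaction).** The nitronate can ring-open by retro-oxa-Michael, and ketone 9 is enolisable and air-sensitive.
   Fallback: avoid the nitronate by reducing nitrochromene 7 directly to the chroman-3-one oxime (SnCl2·2H2O or Zn/AcOH) and deoximating reductively (aq. TiCl3) to 9. If the nitro series fails altogether, reach 9 from the flav-3-ene as in fallback 1.

3. **Step 6 (hydrogenation with dynamic kinetic resolution).** The acidic β-tetralone-like ketone may inhibit the catalyst as its enolate or give insufficient ee, and the sense of induction rests on analogy.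
   Fallback: reduce racemic 9 with L-Selectride (THF, −78 °C) to racemic cis-10, then resolve by lipase-catalysed kinetic acylation or preparative chiral chromatography. The unwanted enantiomer is recycled by Dess–Martin oxidation back to 9.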